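**Plan**

- Retrosynthesis: the epoxide and the C15 aldehyde go back to an (E)-allylic alcohol (Sharpless epoxidation, oxidation). C13=C14 and C8=C17 are cut by two olefinations of an 8,13-diketone. Ring A is cut at C3–C4, C9–C11 and C10–C1 by two conjugate additions on one cyclohexenone.
- Forward: ring B comes from ethyl 2-methyl-4-oxocyclohex-2-ene-1-carboxylate, whose ester carbon becomes C4. C10 and C9 are alkylated, the ester is turned into an (E)-2-alkylbutenedioate, ring A is closed last through C3–C4, then the side chain is finished.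
- Feature used: C3 is a carbonyl-level carbon next to the quaternary C4, and the 4α-methyl (C18) can carry a temporary carboxyl group. C3(=O) and that carboxyl are then 1,4-related with C4 β to it, so ring A (C1, C2, C3, C4, C5, C10) is the retron of an intramolecular Stetter reaction. The helper carboxyl leaves later as CO2; two dioxolanes mask C8 and C13.
- Stereochemistry: C5 by copper-catalysed kinetic resolution (step 1); C10 anti to the C5 ester; C4 by allylic A(1,3) strain in the key step; C3 by equatorial hydride delivery; C9 by equilibration next to the C8 ketone; C13 and C14 by the tartrate reagent.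

Key step: step 8

Remark: locants C1–C20 are those of the labdane skeleton of the target. The ligand enantiomer in step 1 ((4S,5S) is written) is the one that makes (R)-1 the fast-reacting enantiomer and is to be fixed in a pilot run. C9 is left undefined in 6–15 and is set by equilibration in steps 10 and 12.

**Route**

Step 1
Reactants: 1 ethyl 2-methyl-4-oxocyclohex-2-ene-1-carboxylate (racemic); 2 but-3-en-1-ylmagnesium bromide (0.55 equiv)
Product: 4 ethyl (1R,2R)-2-(but-3-en-1-yl)-2-methyl-4-[(trimethylsilyl)oxy]cyclohex-3-ene-1-carboxylate, via bromomagnesium enolate 3 (not isolated)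
Conditions: Cu(OTf)2 (3 mol %), (4S,5S)-1,3-bis(2-methoxybenzyl)-4,5-diphenyl-4,5-dihydroimidazolium chloride (4 mol %), Et2O, −30 °C; then Me3SiCl, Et3N, −30 °C → rt
Reagents that add atoms: chlorotrimethylsilane, C[Si](C)(C)Cl
Why: Copper-catalysed asymmetric conjugate addition of a Grignard reagent to a β-methylcyclohexenone, run as a kinetic resolution: the chiral copper–carbene complex should consume (R)-1, the butenyl group enters anti to the C5 ester and so sets C10 trans, and unreacted (S)-1 racemises through its dienol with a trace of base and is recycled.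

Step 2
Reactants: 4 silyl enol ether; 5 but-3-en-2-one
Product: 6 ethyl (1R,2R)-2-(but-3-en-1-yl)-2-methyl-4-oxo-3-(3-oxobutyl)cyclohexane-1-carboxylate (both epimers at ring C3, which is C9 of the target)
Conditions: 5 (1.5 equiv), TiCl4 (1.1 equiv), CH2Cl2, −78 °C; aq. NaHCO3
Reagents that add atoms: none
Why: Mukaiyama–Michael addition, in which the regiodefined silyl enol ether attacks the TiCl4-activated enone through C9 only, so the 3-oxobutyl chain (C11, C12, C13, C16) is placed next to the quaternary carbon.

Step 3
Reactants: 6 diketo ester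
Product: 7 bis(1,3-dioxolane) of 6 (ring ketone C8 and side-chain ketone C13 both acetalised)
Conditions: Me3SiOCH2CH2OSiMe3 (4 equiv), Me3SiOTf (5 mol %), CH2Cl2, −78 → 0 °C
Reagents that add atoms: 1,2-bis(trimethylsilyloxy)ethane, C[Si](C)(C)OCCO[Si](C)(C)C
Why: Silyl-triflate-catalysed acetalisation at low temperature masks both ketones without acid-promoted aldol closure of the 1,5-diketone and keeps them out of the Claisen and Stetter steps.

Step 4
Reactants: 7 bis-dioxolane ester; 8 tert-butyl acetate
Product: 9 tert-butyl β-keto ester (the CO2Et of 7 replaced by C(=O)CH2CO2t-Bu; the ketone carbon is C4, the CH2 is C18)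
Conditions: 8 (3.5 equiv), LiN(i-Pr)2 (3.5 equiv), THF, −78 °C; then 7, −78 → −20 °C; aq. NH4Cl
Reagents that add atoms: none
Why: Crossed Claisen condensation, in which excess lithium enolate of tert-butyl acetate acylates on the ethyl ester and the product is held as its enolate, which should prevent over-addition and epimerisation at C5.

Step 5
Reactants: 9 β-keto ester
Product: 10 (E)-enol triflate of 9 (TfO on C4, trans to CO2t-Bu)
Conditions: Tf2O (1.5 equiv), aq. Me4NOH, toluene, 5 °C
Reagents that add atoms: trifluoromethanesulfonic anhydride, O=S(=O)(OS(=O)(=O)C(F)(F)F)C(F)(F)F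
Why: O-triflation of the β-keto ester enolate with the non-chelating tetramethylammonium counter-ion should give the (E)-enol triflate, the geometry that the next step retains.

Step 6
Reactants: 10 enol triflate
Product: 11 4-tert-butyl 1-methyl (2E)-2-(ring B residue)but-2-enedioate (CO2Me on C4, CO2t-Bu on C18, the two esters trans)
Conditions: Pd(OAc)2 (5 mol %), Ph2P(CH2)3PPh2 (6 mol %), CO (1 atm), MeOH, Et3N, DMF, 50 °C
Reagents that add atoms: carbon monoxide, [C-]#[O+]; methanol, CO
Why: Palladium-catalysed methoxycarbonylation of an enol triflate (oxidative addition, CO insertion, methanolysis) proceeds with retention of alkene geometry and installs C19 as the methyl ester.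

Step 7
Reactants: 11 butenedioate with terminal alkene
Product: 12 aldehyde (the but-3-enyl group of 11 cut to 3-oxopropyl, C3 = CHO)
Conditions: O3, CH2Cl2, −78 °C (Sudan Red 7B end point); then PPh3, −78 °C → rt
Reagents that add atoms: ozone, [O-][O+]=O
Why: Ozonolysis is chemoselective because electrophilic ozone cleaves the isolated terminal alkene far faster than the electron-poor butenedioate, and PPh3 reduces the ozonide to the aldehyde.

Step 8
Reactants: 12 aldehyde
Product: 13 ring A ketone (trans-decalin, 5α-H, 10β-CH3; C3 ketone; C4 with β (axial) CO2Me and α (equatorial) CH2CO2t-Bu; C8 and C13 as dioxolanes)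
Conditions: 2-(pentafluorophenyl)-6,7-dihydro-5H-pyrrolo[2,1-c][1,2,4]triazol-2-ium tetrafluoroborate (20 mol %), KN(SiMe3)2 (18 mol %), toluene, 25 → 45 °C
Reagents that add atoms: none
Why: The carbene from the triazolium salt adds to the C3 aldehyde and, after proton transfer, gives the amino enol (acyl-anion equivalent), which attacks C4 of the butenedioate; proton transfer to C18 and loss of the carbene give the C3 ketone, as in known intramolecular Stetter reactions that build α-quaternary cyclic ketones from trisubstituted acceptors. Ring A (C3, C4, C5, C10, C1, C2) closes 6-exo-trig through a chair in which both arms are equatorial on ring B, so the ring fusion stays trans. C4 is the only new stereocentre: in the (E)-alkene the CO2t-Bu group on C18 is cis to C5, so A(1,3) strain holds C5–H in the alkene plane, and C3, tethered through C10, must add to the face that leaves the C18 arm equatorial (α) and the methyl ester axial (β), syn to the C10 methyl. The step needs attack at the fully substituted C4 and not at C18 (7-endo), which ring size should secure, and it needs the aldehyde to be the only free carbonyl, which the two dioxolanes secure by blocking a crossed benzoin reaction with C8. The alkene geometry from steps 5 and 6 is therefore part of the stereocontrol.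

Step 9
Reactants: 13 ring A ketone
Product: 15 3α-acetate (axial OAc at C3; otherwise as 13), via lithium 3α-alkoxide 14 (not isolated)
Conditions: LiBH(s-Bu)3 (1.3 equiv), THF, −78 °C; then Ac2O (5 equiv), DMAP, −78 → 0 °C
Reagents that add atoms: acetic anhydride, CC(=O)OC(C)=O
Why: The bulky borohydride should attack the C3 ketone along the equatorial trajectory, away from the axial hydrogens at C1 and C5, to give the axial 3α-alkoxide, which is acetylated in the same flask before it can lactonise onto the cis tert-butyl ester.

Step 10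
Reactants: 15 3α-acetate
Product: 16 diketo acid (3α-OAc, 4β-CO2Me, 4α-CH2CO2H, C8 ketone, 9β-(3-oxobutyl))
Conditions: CF3CO2H–H2O (9:1), CH2Cl2, 0 °C → rt
Reagents that add atoms: water, O
Why: Aqueous acid cleaves the tert-butyl ester by alkyl–oxygen fission and hydrolyses both dioxolanes while the hindered axial acetate and the neopentyl methyl ester should survive, and the freed C8 ketone lets C9 equilibrate through its enol to the equatorial (β) side chain.

Step 11
Reactants: 16 diketo acid
Product: 17 methyl 3α-acetoxy-8,13-dioxo-14,15,17-trinorlabdan-19-oate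
Conditions: 9-mesityl-10-methylacridinium tetrafluoroborate (5 mol %), PhSSPh (10 mol %), i-Pr2NEt (20 mol %), CF3CH2OH, 450 nm LEDs, rt
Reagents that add atoms: none
Why: Photoredox hydrodecarboxylation, in which the excited acridinium oxidises the carboxylate, loss of CO2 gives the primary C18 radical and thiophenol formed from the disulfide transfers hydrogen, turns the helper CH2CO2H into the 4α-methyl group.

Step 12
Reactants: 17 diketone; 18 diethyl {2-[methoxy(methyl)amino]-2-oxoethyl}phosphonate
Product: 19 (13E)-N-methoxy-N-methyl amide (C13(CH3)=C14H–C15(=O)N(OMe)Me; C8 ketone kept)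
Conditions: 18 (1.5 equiv), NaH (1.4 equiv), THF, 0 °C → rt
Reagents that add atoms: none
Why: Horner–Wadsworth–Emmons olefination should select the unhindered methyl ketone over the C8 ketone, which is flanked by C9 and the quaternary C10, and give mainly the (E)-alkene, the minor (Z)-isomer being removed by chromatography.

Step 13
Reactants: 19 keto amide
Product: 20 methyl 3α-acetoxy-15-[methoxy(methyl)amino]-15-oxolabda-8(17),13E-dien-19-oate
Conditions: Ph3PCH3Br (3 equiv), KN(SiMe3)2 (2.9 equiv), THF, 0 °C; then 19, 0 → 45 °C
Reagents that add atoms: methyltriphenylphosphonium bromide, C[P+](c1ccccc1)(c1ccccc1)c1ccccc1.[Br-]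
Why: Wittig methylenation of the hindered C8 ketone with base-free Ph3P=CH2 should spare the hindered acetate and esters, and any 9-epimer would equilibrate to the 9β side chain before olefination.

Step 14
Reactants: 20 dienyl amide
Product: 22 methyl 3α-acetoxy-15-hydroxylabda-8(17),13E-dien-19-oate, via enal 21 (not isolated)
Conditions: Cp2Zr(H)Cl (1.5 equiv), THF, rt, 20 min; then NaBH4, CeCl3·7H2O, MeOH, −20 °C
Reagents that add atoms: none
Why: The zirconium hydride reduces the N-methoxy-N-methyl amide to the aldehyde level faster than it touches esters or the hindered 1,1-disubstituted alkene, and Luche reduction of the released enal is 1,2-selective and spares the acetate.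

Step 15
Reactants: 22 (E)-allylic alcohol
Product: 23 methyl (13R,14R)-3α-acetoxy-13,14-epoxy-15-hydroxylabd-8(17)-en-19-oate
Conditions: Ti(Oi-Pr)4 (10 mol %), D-(−)-diethyl tartrate (12 mol %), t-BuOOH (2 equiv), 4 Å molecular sieves, CH2Cl2, −20 °C
Reagents that add atoms: tert-butyl hydroperoxide, CC(C)(C)OO
Why: Sharpless asymmetric epoxidation is reagent-controlled: the titanium–D-(−)-tartrate complex delivers oxygen to the face of the (E)-allylic alcohol that gives the (13R,14R)-epoxy alcohol, independently of the remote ring stereocentres, and leaves the exocyclic alkene untouched.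

Step 16
Reactants: 23 epoxy alcohol
Product: 24 methyl (13R,14S)-3α-acetoxy-13,14-epoxy-15-oxolabd-8(17)-en-19-oate (the target)
Conditions: Dess–Martin periodinane (1.3 equiv), NaHCO3, CH2Cl2, 0 °C → rt
Reagents that add atoms: none
Why: Buffered Dess–Martin oxidation converts the primary epoxy alcohol into the epoxy aldehyde without epimerising C14 or opening the epoxide.

**Compound list**

1 | ethyl 2-methyl-4-oxocyclohex-2-ene-1-carboxylate (racemic) | CCOC(=O)C1CCC(=O)C=C1C | starting material
2 | but-3-en-1-ylmagnesium bromide | C=CCC[Mg]Br | starting material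
3 | bromomagnesium enolate of the 1,4-adduct | C1(O[Mg]Br)=C[C@@](C)(CCC=C)[C@H](C(=O)OCC)CC1 | intermediate (not isolated)
4 | ethyl (1R,2R)-2-(but-3-en-1-yl)-2-methyl-4-[(trimethylsilyl)oxy]cyclohex-3-ene-1-carboxylate | C1(O[Si](C)(C)C)=C[C@@](C)(CCC=C)[C@H](C(=O)OCC)CC1 | intermediate
5 | but-3-en-2-one | CC(=O)C=C | starting material
6 | ethyl (1R,2R)-2-(but-3-en-1-yl)-2-methyl-4-oxo-3-(3-oxobutyl)cyclohexane-1-carboxylate (C9 epimers) | O=C1CC[C@@H](C(=O)OCC)[C@](C)(CCC=C)C1CCC(C)=O | intermediate
7 | bis(1,3-dioxolane) of 6 | O1CCOC12CC[C@@H](C(=O)OCC)[C@](C)(CCC=C)C2CCC3(C)OCCO3 | intermediate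
8 | tert-butyl acetate | CC(=O)OC(C)(C)C | starting material
9 | tert-butyl β-keto ester from 7 | O1CCOC12CC[C@@H](C(=O)CC(=O)OC(C)(C)C)[C@](C)(CCC=C)C2CCC3(C)OCCO3 | intermediate
10 | (E)-enol triflate of 9 | O1CCOC12CC[C@@H](/C(OS(=O)(=O)C(F)(F)F)=C\C(=O)OC(C)(C)C)[C@](C)(CCC=C)C2CCC3(C)OCCO3 | intermediate
11 | 4-tert-butyl 1-methyl (2E)-2-(ring B residue)but-2-enedioate | O1CCOC12CC[C@@H](/C(C(=O)OC)=C\C(=O)OC(C)(C)C)[C@](C)(CCC=C)C2CCC3(C)OCCO3 | intermediate
12 | C3 aldehyde of 11 | O1CCOC12CC[C@@H](/C(C(=O)OC)=C\C(=O)OC(C)(C)C)[C@](C)(CCC=O)C2CCC3(C)OCCO3 | intermediate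
13 | ring A 3-ketone with 4β-CO2Me and 4α-CH2CO2t-Bu | O1CCOC12CC[C@@H]3[C@](C)(CCC(=O)[C@]3(CC(=O)OC(C)(C)C)C(=O)OC)C2CCC4(C)OCCO4 | intermediate
14 | lithium 3α-alkoxide from 13 | O1CCOC12CC[C@@H]3[C@](C)(CC[C@@H](O[Li])[C@]3(CC(=O)OC(C)(C)C)C(=O)OC)C2CCC4(C)OCCO4 | intermediate (not isolated)
15 | 3α-acetate | O1CCOC12CC[C@@H]3[C@](C)(CC[C@@H](OC(C)=O)[C@]3(CC(=O)OC(C)(C)C)C(=O)OC)C2CCC4(C)OCCO4 | intermediate
16 | diketo acid (4α-CH2CO2H) | O=C1CC[C@@H]2[C@](C)(CC[C@@H](OC(C)=O)[C@]2(CC(=O)O)C(=O)OC)[C@H]1CCC(C)=O | intermediate
17 | methyl 3α-acetoxy-8,13-dioxo-14,15,17-trinorlabdan-19-oate | O=C1CC[C@@H]2[C@](C)(CC[C@@H](OC(C)=O)[C@]2(C)C(=O)OC)[C@H]1CCC(C)=O | intermediate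
18 | diethyl {2-[methoxy(methyl)amino]-2-oxoethyl}phosphonate | CCOP(=O)(CC(=O)N(C)OC)OCC | starting material
19 | (13E)-N-methoxy-N-methyl amide with C8 ketone | O=C1CC[C@@H]2[C@](C)(CC[C@@H](OC(C)=O)[C@]2(C)C(=O)OC)[C@H]1CC/C(C)=C/C(=O)N(C)OC | intermediate
20 | methyl 3α-acetoxy-15-[methoxy(methyl)amino]-15-oxolabda-8(17),13E-dien-19-oate | C=C1CC[C@@H]2[C@](C)(CC[C@@H](OC(C)=O)[C@]2(C)C(=O)OC)[C@H]1CC/C(C)=C/C(=O)N(C)OC | intermediate
21 | methyl 3α-acetoxy-15-oxolabda-8(17),13E-dien-19-oate | C=C1CC[C@@H]2[C@](C)(CC[C@@H](OC(C)=O)[C@]2(C)C(=O)OC)[C@H]1CC/C(C)=C/C=O | intermediate (not isolated)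
22 | methyl 3α-acetoxy-15-hydroxylabda-8(17),13E-dien-19-oate | C=C1CC[C@@H]2[C@](C)(CC[C@@H](OC(C)=O)[C@]2(C)C(=O)OC)[C@H]1CC/C(C)=C/CO | intermediate
23 | methyl (13R,14R)-3α-acetoxy-13,14-epoxy-15-hydroxylabd-8(17)-en-19-oate | C=C1CC[C@@H]2[C@](C)(CC[C@@H](OC(C)=O)[C@]2(C)C(=O)OC)[C@H]1CC[C@@]1(C)O[C@@H]1CO | intermediate
24 | methyl (13R,14S)-3α-acetoxy-13,14-epoxy-15-oxolabd-8(17)-en-19-oate | C=C1CC[C@@H]2[C@](C)(CC[C@@H](OC(C)=O)[C@]2(C)C(=O)OC)[C@H]1CC[C@@]1(C)O[C@@H]1C=O | target

**Step count and risks**

Total: 16 steps. Longest linear sequence: 16 steps (1 → 24).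

Steps most likely to fail:

Step 8. The conjugate addition may be slow at the fully substituted C4, which is shielded by C5 and the quaternary C10; attack may go to C18 (7-endo); or base may move the double bond toward C5. The fallback sets out from 12 and returns at 13. SmI2 (2.5 equiv) with t-BuOH in THF–HMPA at −78 °C should trigger a reductive 6-exo ketyl–olefin radical cyclisation onto C4, under the same allylic-strain control, to give the ring A 3-hydroxy diester F1 (both C3 epimers). Dess–Martin oxidation of F1 should then give 13.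

Step 1. The catalyst may discriminate poorly between the two enantiomers of 1, or the Grignard reagent may deprotonate 1 at C5 instead of adding. In the fallback the addition is run without a chiral ligand (CuBr·SMe2, Me3SiCl, THF, −78 °C) and the racemate is carried through steps 2–8. The fallback proper sets out from racemic 13 and returns at 15. An (R)-selective ketoreductase (alcohol dehydrogenase class, NADP+, propan-2-ol for cofactor recycling, phosphate buffer, 30 °C) should reduce only the enantiomer of 13 drawn here to the 3α-alcohol F2. F2 is separated from the unreduced antipode and acetylated (Ac2O, DMAP, pyridine) to 15.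

Step 4. Acylation of the hindered ester may be incomplete, or enolisation may epimerise C5. The fallback sets out from 7 and returns at 9. i-Bu2AlH (1.1 equiv, toluene, −78 °C) should stop at the aldehyde F3. Roskamp homologation of F3 with tert-butyl diazoacetate and SnCl2 (10 mol %) in CH2Cl2 should give 9 by 1,2-hydride shift with loss of nitrogen, without any strong base.

Further compounds
F1 | step 8 | ring A 3-hydroxy diester (C3 epimers; otherwise as 13) | O1CCOC12CC[C@@H]3[C@](C)(CCC(O)[C@]3(CC(=O)OC(C)(C)C)C(=O)OC)C2CCC4(C)OCCO4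
F2 | step 1 | 3α-alcohol (free hydroxyl form of 14) | O1CCOC12CC[C@@H]3[C@](C)(CC[C@@H](O)[C@]3(CC(=O)OC(C)(C)C)C(=O)OC)C2CCC4(C)OCCO4
F3 | step 4 | aldehyde from 7 (CO2Et reduced to CHO) | O1CCOC12CC[C@@H](C=O)[C@](C)(CCC=C)C2CCC3(C)OCCO3
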